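**Plan**

- Retrosynthesis: the vanillyl group on C3 is cut first (enolate alkylation). Ring bonds O1–C5 and C3–C4 of the butyrolactone are then cut together, after two chlorines are placed on C3 and an arylthio group on C5. This leaves dichloroketene and a (Z)-alkenyl p-tolyl sulfoxide that already carries the silylated benzylic carbinol.
- Forward: vanillin → silylated aryl propargylic alcohol (resolved) → alkynyl sulfoxide → (Z)-alkenyl sulfoxide → lactone ring in one step (ketene lactonization) → removal of Cl and S → trans benzylation at C3 → global desilylation.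
- Stereochemistry: the carbinol carbon comes from a lipase resolution; ring C4 from chirality transfer from sulfur (Andersen sulfinate) in the [3,3] shift; C3 from alkylation anti to the C4 substituent.
- Enabling feature: ring atoms C3, C2(=O) and O1 are the three atoms of a ketene, and C4–C5 is a two-carbon unit whose C5 is an O-bound CH2 next to the stereogenic C4. A vinyl sulfoxide offers exactly this pair as acceptor for the ketene carbon (at C4) and the carboxylate oxygen (at C5).

Key step: step 7

Remark: the target is taken as the (3R,4R)-lactone with an (S)-carbinol (7-hydroxymatairesinol series); the sense of the lipase resolution and of the sulfur-to-carbon chirality transfer is assigned from the Kazlauskas and chair models, not from a measured result.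

Abbreviations: TBS = tert-butyldimethylsilyl; Tol = 4-methylphenyl.

**Step 1**
Reactants: 1 vanillin
Product: 2 4-(TBSO)-3-methoxybenzaldehyde
Conditions: TBSCl, imidazole, DMF, rt
Reagents that add atoms: tert-butyldimethylsilyl chloride, C[Si](C)(Cl)C(C)(C)C
Why: Imidazole-promoted silylation of the phenol; the silyl ether should withstand every later organometallic, radical and enolate step and leaves with fluoride at the end.

**Step 2**
Reactants: 2 4-(TBSO)-3-methoxybenzaldehyde
Product: 3 rac-1-[4-(TBSO)-3-methoxyphenyl]prop-2-yn-1-ol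
Conditions: HC≡CMgBr, THF, 0 °C; aq. NH4Cl
Reagents that add atoms: ethynylmagnesium bromide, C#C[Mg]Br
Why: Grignard 1,2-addition of the acetylide to the aryl aldehyde installs the two carbons that become C4 and C5 of the lactone; the carbinol forms racemic and is resolved in step 3.

**Step 3**
Reactants: 3 rac-1-[4-(TBSO)-3-methoxyphenyl]prop-2-yn-1-ol
Product: 4 (S)-1-[4-(TBSO)-3-methoxyphenyl]prop-2-yn-1-ol (the enantiomer that is not acylated)
Conditions: Novozym 435 (immobilised Candida antarctica lipase B), vinyl acetate, MTBE, 30 °C, run to just past half conversion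
Reagents that add atoms: none
Why: Lipase-catalysed kinetic resolution by irreversible transesterification: with aryl as the large and ethynyl as the medium group, Kazlauskas' rule predicts acylation of the (R)-alcohol, so the (S)-alcohol 4 should remain and set the carbinol stereocentre.

**Step 4**
Reactants: 4 (S)-1-[4-(TBSO)-3-methoxyphenyl]prop-2-yn-1-ol
Product: 5 (S)-3-(TBSO)-3-[4-(TBSO)-3-methoxyphenyl]prop-1-yne
Conditions: TBSCl, imidazole, DMF, rt
Reagents that add atoms: tert-butyldimethylsilyl chloride, C[Si](C)(Cl)C(C)(C)C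
Why: Standard silylation of the secondary alcohol, needed because a free hydroxyl would be acylated by the sulfinate in step 5 and by the ketene in step 7.

**Step 5**
Reactants: 5 (S)-3-(TBSO)-3-[4-(TBSO)-3-methoxyphenyl]prop-1-yne; 6 (1R,2S,5R)-menthyl (S)-4-methylbenzenesulfinate
Product: 8 (R)-3-(TBSO)-3-[4-(TBSO)-3-methoxyphenyl]-1-[(S)-Tol-sulfinyl]prop-1-yne, via alkynylmagnesium bromide 7 (not isolated)
Conditions: EtMgBr, THF, 0 °C → rt; then added to 6 in toluene, −20 °C
Reagents that add atoms: none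
Why: Andersen sulfoxide synthesis: the alkynyl Grignard displaces menthoxide at sulfur with inversion, so the (S)-sulfinate should give the sulfoxide with the sulfur configuration shown (descriptor S because the alkynyl group outranks tolyl; the carbinol descriptor changes to R for the same reason, not by inversion).

**Step 6**
Reactants: 8 alkynyl sulfoxide
Product: 9 (S,Z)-3-(TBSO)-3-[4-(TBSO)-3-methoxyphenyl]-1-[(R)-Tol-sulfinyl]prop-1-ene
Conditions: H2 (1 atm), RhCl(PPh3)3 (5 mol%), benzene/EtOH, rt
Reagents that add atoms: none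
Why: Homogeneous syn hydrogenation of a 1-alkynyl sulfoxide with Wilkinson's catalyst stops at the (Z)-alkenyl sulfoxide (known for this substrate class) and touches neither sulfur nor the carbinol centre.

**Step 7**
Reactants: 9 (Z)-alkenyl sulfoxide
Product: 12 (4S,5R)-3,3-dichloro-4-{(S)-(TBSO)[4-(TBSO)-3-methoxyphenyl]methyl}-5-(Tol-sulfanyl)oxolan-2-one, via acyloxysulfonium enolate 10 (not isolated), via thionium carboxylate 11 (not isolated)
Conditions: Cl3CCOCl (slow addition), Zn/Cu couple, THF, −45 → 0 °C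
Reagents that add atoms: trichloroacetyl chloride, O=C(Cl)C(Cl)(Cl)Cl (source of dichloroketene, ClC(Cl)=C=O)
Why: Ketene lactonization of a vinyl sulfoxide (Marino lactonization): the sulfinyl oxygen is acylated by dichloroketene to enolate 10, which undergoes a [3,3]-sigmatropic shift through a chair (the S–O bond breaks, the CCl2 carbon bonds to the β-vinyl carbon) to thionium carboxylate 11, whose carboxylate then adds to the thionium carbon. It is an additive Pummerer-type process; the closest precedent is the dichloroketene lactonization of optically active 1-alkenyl p-tolyl sulfoxides, a known route to β-substituted γ-butyrolactones. The lactone ring closes by 5-exo-trig attack of the carboxylate oxygen on the C=S+ carbon, which the new C–C bond holds next to it. Ring C4 is set by chirality transfer from sulfur: in the chair the tolyl group sits pseudo-equatorial and the sulfur lone pair points toward the cis substituent (allylic 1,3-strain in the Z-alkene), so the enolate carbon should reach one face only, which for the (R)-(Z)-sulfoxide is the face leading to the required centre; C5 follows from suprafacial syn addition (4,5-cis) and is erased in step 8, and the silyloxy carbinol carbon is a spectator. The step needs O-acylation of the sulfoxide over any other site and face control by sulfur over the allylic stereocentre; full silylation of the hydroxyls, the absence of other alkenes and the sulfur-bound, intramolecular delivery of the enolate should secure this.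

**Step 8**
Reactants: 12 dichloro sulfide lactone
Product: 15 (R)-4-{(S)-(TBSO)[4-(TBSO)-3-methoxyphenyl]methyl}oxolan-2-one, via monochloro sulfide lactone 13 (not isolated), via sulfide lactone 14 (not isolated)
Conditions: n-Bu3SnH (4 equiv), AIBN (cat.), toluene, 90 °C
Reagents that add atoms: none
Why: Radical chain reduction with the stannane removes both α-carbonyl chlorines and then the arylthio group of the O,S-acetal (via the α-oxy radical), which erases C5 as a stereocentre and leaves C4 and the carbinol untouched.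

**Step 9**
Reactants: 2 4-(TBSO)-3-methoxybenzaldehyde
Product: 16 [4-(TBSO)-3-methoxyphenyl]methanol
Conditions: NaBH4, MeOH, 0 °C
Reagents that add atoms: none
Why: Borohydride reduction of the aldehyde; the aryl silyl ether should be stable at 0 °C.

**Step 10**
Reactants: 16 [4-(TBSO)-3-methoxyphenyl]methanol
Product: 17 4-(bromomethyl)-2-methoxy-1-(TBSO)benzene
Conditions: CBr4, PPh3, CH2Cl2, 0 °C
Reagents that add atoms: carbon tetrabromide, BrC(Br)(Br)Br
Why: Appel bromination under neutral conditions, chosen because acid would cleave the aryl silyl ether; the electron-rich benzylic bromide is used at once.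

**Step 11**
Reactants: 15 (R)-4-{(S)-(TBSO)[4-(TBSO)-3-methoxyphenyl]methyl}oxolan-2-one; 17 4-(bromomethyl)-2-methoxy-1-(TBSO)benzene
Product: 19 (3R,4R)-3-[4-(TBSO)-3-methoxybenzyl]-4-{(S)-(TBSO)[4-(TBSO)-3-methoxyphenyl]methyl}oxolan-2-one, via lithium enolate 18 (not isolated)
Conditions: LiN(SiMe3)2, THF, −78 °C; then 17, DMPU, −78 → −30 °C
Reagents that add atoms: none
Why: Alkylation of a β-substituted γ-butyrolactone enolate occurs anti to the C4 substituent, the standard way to the 3,4-trans pattern of dibenzylbutyrolactone lignans, so C3 should form with the (R) configuration.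

**Step 12**
Reactants: 19 tris-silyl ether
Product: 20 (3R,4R)-3-(4-hydroxy-3-methoxybenzyl)-4-[(S)-hydroxy(4-hydroxy-3-methoxyphenyl)methyl]oxolan-2-one
Conditions: TBAF, AcOH (1:1), THF, 0 °C → rt
Reagents that add atoms: none
Why: Fluoride buffered with acetic acid cleaves the two aryl and the benzylic silyl ethers without free alkoxide or phenoxide, which would epimerise the 4-hydroxybenzylic carbinol through a quinone methide or move the lactone onto the secondary hydroxyl.

**Compound list**

1 | vanillin | COc1cc(C=O)ccc1O | starting material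
2 | 4-(TBSO)-3-methoxybenzaldehyde | COc1cc(C=O)ccc1O[Si](C)(C)C(C)(C)C | intermediate
3 | rac-1-[4-(TBSO)-3-methoxyphenyl]prop-2-yn-1-ol | C#CC(O)c1ccc(O[Si](C)(C)C(C)(C)C)c(OC)c1 | intermediate
4 | (S)-1-[4-(TBSO)-3-methoxyphenyl]prop-2-yn-1-ol | C#C[C@H](O)c1ccc(O[Si](C)(C)C(C)(C)C)c(OC)c1 | intermediate
5 | (S)-3-(TBSO)-3-[4-(TBSO)-3-methoxyphenyl]prop-1-yne | C#C[C@H](O[Si](C)(C)C(C)(C)C)c1ccc(O[Si](C)(C)C(C)(C)C)c(OC)c1 | intermediate
6 | (1R,2S,5R)-menthyl (S)-4-methylbenzenesulfinate | CC(C)[C@@H]1CC[C@@H](C)C[C@H]1O[S@](=O)c1ccc(C)cc1 | starting material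
7 | alkynylmagnesium bromide of 5 | Br[Mg]C#C[C@H](O[Si](C)(C)C(C)(C)C)c1ccc(O[Si](C)(C)C(C)(C)C)c(OC)c1 | intermediate (not isolated)
8 | (R)-3-(TBSO)-3-[4-(TBSO)-3-methoxyphenyl]-1-[(S)-Tol-sulfinyl]prop-1-yne | COc1cc([C@@H](O[Si](C)(C)C(C)(C)C)C#C[S@@](=O)c2ccc(C)cc2)ccc1O[Si](C)(C)C(C)(C)C | intermediate
9 | (S,Z)-3-(TBSO)-3-[4-(TBSO)-3-methoxyphenyl]-1-[(R)-Tol-sulfinyl]prop-1-ene | COc1cc([C@@H](O[Si](C)(C)C(C)(C)C)/C=C\[S@@](=O)c2ccc(C)cc2)ccc1O[Si](C)(C)C(C)(C)C | intermediate
10 | acyloxysulfonium enolate (O-acylated sulfoxide) | COc1cc([C@@H](O[Si](C)(C)C(C)(C)C)/C=C\[S@@+](OC([O-])=C(Cl)Cl)c2ccc(C)cc2)ccc1O[Si](C)(C)C(C)(C)C | intermediate (not isolated)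
11 | thionium carboxylate after the [3,3] shift | Cc1ccc([S+]=C[C@@H](C(Cl)(Cl)C(=O)[O-])[C@H](O[Si](C)(C)C(C)(C)C)c2ccc(O[Si](C)(C)C(C)(C)C)c(OC)c2)cc1 | intermediate (not isolated)
12 | (4S,5R)-3,3-dichloro-4-{(S)-(TBSO)[4-(TBSO)-3-methoxyphenyl]methyl}-5-(Tol-sulfanyl)oxolan-2-one | Cc1ccc(S[C@H]2OC(=O)C(Cl)(Cl)[C@H]2[C@H](O[Si](C)(C)C(C)(C)C)c2ccc(O[Si](C)(C)C(C)(C)C)c(OC)c2)cc1 | intermediate
13 | 3-chloro analogue of 12 (one chlorine removed; C3 unassigned) | Cc1ccc(S[C@H]2OC(=O)C(Cl)[C@H]2[C@H](O[Si](C)(C)C(C)(C)C)c2ccc(O[Si](C)(C)C(C)(C)C)c(OC)c2)cc1 | intermediate (not isolated)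
14 | (4S,5R)-4-{(S)-(TBSO)[4-(TBSO)-3-methoxyphenyl]methyl}-5-(Tol-sulfanyl)oxolan-2-one | Cc1ccc(S[C@H]2OC(=O)C[C@H]2[C@H](O[Si](C)(C)C(C)(C)C)c2ccc(O[Si](C)(C)C(C)(C)C)c(OC)c2)cc1 | intermediate (not isolated)
15 | (R)-4-{(S)-(TBSO)[4-(TBSO)-3-methoxyphenyl]methyl}oxolan-2-one | O=C1C[C@H](CO1)[C@H](O[Si](C)(C)C(C)(C)C)c1ccc(O[Si](C)(C)C(C)(C)C)c(OC)c1 | intermediate
16 | [4-(TBSO)-3-methoxyphenyl]methanol | COc1cc(CO)ccc1O[Si](C)(C)C(C)(C)C | intermediate
17 | 4-(bromomethyl)-2-methoxy-1-(TBSO)benzene | COc1cc(CBr)ccc1O[Si](C)(C)C(C)(C)C | intermediate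
18 | lithium enolate of 15 | [Li]OC1=C[C@H](CO1)[C@H](O[Si](C)(C)C(C)(C)C)c1ccc(O[Si](C)(C)C(C)(C)C)c(OC)c1 | intermediate (not isolated)
19 | (3R,4R)-3-[4-(TBSO)-3-methoxybenzyl]-4-{(S)-(TBSO)[4-(TBSO)-3-methoxyphenyl]methyl}oxolan-2-one | COc1cc(C[C@H]2C(=O)OC[C@@H]2[C@H](O[Si](C)(C)C(C)(C)C)c2ccc(O[Si](C)(C)C(C)(C)C)c(OC)c2)ccc1O[Si](C)(C)C(C)(C)C | intermediate
20 | (3R,4R)-3-(4-hydroxy-3-methoxybenzyl)-4-[(S)-hydroxy(4-hydroxy-3-methoxyphenyl)methyl]oxolan-2-one | COc1cc(C[C@H]2C(=O)OC[C@@H]2[C@H](O)c2ccc(O)c(OC)c2)ccc1O | target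

**Totals**

Total steps: 12. Longest linear sequence: 10 steps (steps 1 to 8, then 11 and 12).

**Steps most likely to fail**

Step 7. The face control by sulfur may be eroded by a mismatch with the allylic silyloxy stereocentre. The sigmatropic shift may be slow because the branched substituent sits pseudo-axial. The zinc chloride formed may ionise the benzylic silyl ether. The fallback builds the same lactone by an aldol route; it sets out from 2 and comes back at 15. (S)-4-Benzyloxazolidin-2-one is acylated with pent-4-enoyl chloride (n-BuLi, THF, −78 °C) to the imide (S)-4-benzyl-3-(pent-4-enoyl)oxazolidin-2-one F1. Its dibutylboron enolate (Bu2BOTf, i-Pr2NEt, CH2Cl2, −78 → 0 °C) adds to aldehyde 2 to give the Evans syn aldol adduct F2, which should already hold both stereocentres in the required sense. Silylation (TBSOTf, 2,6-lutidine) gives the silyl ether F3. LiBH4 (THF/MeOH, 0 °C) removes the auxiliary and gives the primary alcohol F4. OsO4 (cat.) and NaIO4 with 2,6-lutidine (dioxane/water) cleave the terminal alkene, and the aldehyde closes onto the primary hydroxyl to the lactol F5. Ag2CO3 on Celite (toluene, 80 °C) oxidises F5 to lactone 15.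

Step 6. The hydrogenation may run on to the saturated sulfoxide or stall because sulfur binds to rhodium. The fallback makes the (Z)-alkenyl sulfoxide by sulfinylation of a preformed (Z)-alkenyl metal; it sets out from 5 and comes back at 9. The alkyne is iodinated (N-iodosuccinimide, AgNO3 cat., acetone) to the iodoalkyne F6. Diimide reduction (2-nitrobenzenesulfonyl hydrazide, Et3N, THF/i-PrOH) gives the (Z)-alkenyl iodide F7. Iodine–magnesium exchange (i-PrMgCl·LiCl, THF, −40 °C) gives the (Z)-alkenylmagnesium chloride F8 with retention of geometry. Addition of F8 to sulfinate 6 (inversion at sulfur) gives 9.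

Step 11. C-alkylation of the hindered enolate may be slow while the electron-rich benzylic bromide decomposes, or a second alkylation may follow. The fallback goes through an aldol condensation; it sets out from 15 and comes back at 19. The lithium enolate 18 is added to aldehyde 2 (THF, −78 °C) to give the aldol adduct F9. Mesylation and elimination (MsCl, Et3N; then DBU) give the (E)-benzylidene lactone F10. Hydrogenation (H2, Pd/C, EtOAc) followed by equilibration with DBU gives the trans lactone 19.

**Further compounds**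

F1 | step 7 | (S)-4-benzyl-3-(pent-4-enoyl)oxazolidin-2-one | C=CCCC(=O)N1[C@@H](Cc2ccccc2)COC1=O
F2 | step 7 | (S)-4-benzyl-3-[(2S,3S)-2-allyl-3-hydroxy-3-[4-(TBSO)-3-methoxyphenyl]propanoyl]oxazolidin-2-one | C=CC[C@H](C(=O)N1[C@@H](Cc2ccccc2)COC1=O)[C@H](O)c1ccc(O[Si](C)(C)C(C)(C)C)c(OC)c1
F3 | step 7 | silyl ether of F2 | C=CC[C@H](C(=O)N1[C@@H](Cc2ccccc2)COC1=O)[C@H](O[Si](C)(C)C(C)(C)C)c1ccc(O[Si](C)(C)C(C)(C)C)c(OC)c1
F4 | step 7 | (R)-2-{(S)-(TBSO)[4-(TBSO)-3-methoxyphenyl]methyl}pent-4-en-1-ol | C=CC[C@H](CO)[C@H](O[Si](C)(C)C(C)(C)C)c1ccc(O[Si](C)(C)C(C)(C)C)c(OC)c1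
F5 | step 7 | (4R)-4-{(S)-(TBSO)[4-(TBSO)-3-methoxyphenyl]methyl}oxolan-2-ol (both anomers) | OC1C[C@H](CO1)[C@H](O[Si](C)(C)C(C)(C)C)c1ccc(O[Si](C)(C)C(C)(C)C)c(OC)c1
F6 | step 6 | (R)-1-iodo-3-(TBSO)-3-[4-(TBSO)-3-methoxyphenyl]prop-1-yne | IC#C[C@H](O[Si](C)(C)C(C)(C)C)c1ccc(O[Si](C)(C)C(C)(C)C)c(OC)c1
F7 | step 6 | (S,Z)-1-iodo-3-(TBSO)-3-[4-(TBSO)-3-methoxyphenyl]prop-1-ene | I/C=C\[C@H](O[Si](C)(C)C(C)(C)C)c1ccc(O[Si](C)(C)C(C)(C)C)c(OC)c1
F8 | step 6 | (Z)-alkenylmagnesium chloride from F7 | Cl[Mg]/C=C\[C@H](O[Si](C)(C)C(C)(C)C)c1ccc(O[Si](C)(C)C(C)(C)C)c(OC)c1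
F9 | step 11 | aldol adduct of 15 with 2 (3,4-trans; carbinol epimers) | COc1cc(C(O)[C@H]2C(=O)OC[C@@H]2[C@H](O[Si](C)(C)C(C)(C)C)c2ccc(O[Si](C)(C)C(C)(C)C)c(OC)c2)ccc1O[Si](C)(C)C(C)(C)C
F10 | step 11 | (3E,4R)-3-[4-(TBSO)-3-methoxybenzylidene]-4-{(S)-(TBSO)[4-(TBSO)-3-methoxyphenyl]methyl}oxolan-2-one | COc1cc(/C=C2/C(=O)OC[C@@H]2[C@H](O[Si](C)(C)C(C)(C)C)c2ccc(O[Si](C)(C)C(C)(C)C)c(OC)c2)ccc1O[Si](C)(C)C(C)(C)C
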